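**Retrosynthetic overview**
1. Target 28 ⇐ diol 24 (angelate on the CH2OH, acetate on the ring CHOH, both last) ⇐ enone made by IBX dehydrogenation of a saturated, silyl-protected cage alcohol.
2. Seven-membered ring (formed last) ⇐ new step: hydrogen-atom-transfer radical cyclisation of a 1,1-disubstituted olefin onto a cyclobutanone sulfonylhydrazone with loss of N2; it makes the bond to the quaternary carbon and the cage C–H.
3. Cyclobutane and six-membered ring (formed first, in one step) ⇐ intramolecular ketene–olefin [2+2] of an acyclic acid, with the face chosen by a silyloxy stereocentre that later becomes the enone carbonyl.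
4. Acyclic acid ⇐ geranyl acetate (ozonolysis) + 2-bromoallyl silyl ether (asymmetric NiCl2/CrCl2 coupling) + senecioate dienolate (asymmetric vinylogous Mukaiyama aldol), then CuH conjugate reduction.
5. Ring order: four- and six-membered rings together, then the seven-membered ring.

Assumption: the ester side chain is the (Z)-2-methylbut-2-enoate (angelate) that the SMILES encodes; TBS = tert-butyldimethylsilyl, TIPS = triisopropylsilyl, TBDPS = tert-butyldiphenylsilyl, Ts = 4-methylbenzenesulfonyl.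

**Route**

Step 1
Reactants: 1 2-bromoprop-2-en-1-ol
Product: 2 tert-butyl[(2-bromoprop-2-en-1-yl)oxy]diphenylsilane
Conditions: TBDPSCl, imidazole, CH2Cl2, 0 °C to rt
Reagents that add atoms: tert-butyl(chloro)diphenylsilane, CC(C)(C)[Si](Cl)(c1ccccc1)c1ccccc1
Why: Imidazole-promoted silylation (nucleophilic substitution at silicon) masks the future angelate-bearing CH2OH as a bulky silyl ether; no stereocentre is involved.

Step 2
Reactants: 3 geranyl acetate
Product: 4 (2E)-3-methyl-6-oxohex-2-en-1-yl acetate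
Conditions: O3, CH2Cl2/pyridine, −78 °C; then Me2S
Reagents that add atoms: ozone, [O-][O+]=O
Why: Chemoselective ozonolysis with reductive work-up, because the electron-rich remote trisubstituted olefin reacts much faster than the olefin deactivated by the allylic acetate, which keeps its E geometry.

Step 3
Reactants: 4 (2E)-3-methyl-6-oxohex-2-en-1-yl acetate; 2 tert-butyl[(2-bromoprop-2-en-1-yl)oxy]diphenylsilane
Product: 5 (2E,6R)-6-hydroxy-3-methyl-7-[(TBDPS-oxy)methyl]octa-2,7-dien-1-yl acetate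
Conditions: CrCl2 (3 equiv), NiCl2 (2 mol %), chiral oxazoline–sulfonamide ligand (enantiomer giving 6R), THF, rt; aqueous work-up
Reagents that add atoms: none
Why: Nozaki–Hiyama–Kishi coupling, in which NiCl2 activates the vinyl bromide, the vinyl group passes to chromium and adds to the aldehyde (the acetate is inert), and the chiral sulfonamide ligand on chromium selects the aldehyde face that gives the 6R carbinol, the future acetoxy-bearing ring carbon.

Step 4
Reactants: 5 (2E,6R)-6-hydroxy-3-methyl-7-[(TBDPS-oxy)methyl]octa-2,7-dien-1-yl acetate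
Product: 6 (2E,6R)-3-methyl-7-[(TBDPS-oxy)methyl]-6-(TIPS-oxy)octa-2,7-dien-1-yl acetate
Conditions: TIPSOTf, 2,6-lutidine, CH2Cl2, −78 to 0 °C
Reagents that add atoms: triisopropylsilyl trifluoromethanesulfonate, CC(C)[Si](C(C)C)(C(C)C)OS(=O)(=O)C(F)(F)F
Why: Silyl triflate silylation of the hindered secondary allylic alcohol gives a bulky ether that later steers the radical ring closure and outlasts the TBS ether; the stereocentre is untouched.

Step 5
Reactants: 6 (2E,6R)-3-methyl-7-[(TBDPS-oxy)methyl]-6-(TIPS-oxy)octa-2,7-dien-1-yl acetate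
Product: 7 (2E,6R)-3-methyl-7-[(TBDPS-oxy)methyl]-6-(TIPS-oxy)octa-2,7-dien-1-ol
Conditions: K2CO3 (cat.), MeOH, 0 °C to rt
Reagents that add atoms: none
Why: Base-catalysed transesterification (methanolysis) removes only the acetate, since both silyl ethers are stable to it.

Step 6
Reactants: 7 (2E,6R)-3-methyl-7-[(TBDPS-oxy)methyl]-6-(TIPS-oxy)octa-2,7-dien-1-ol
Product: 8 (2E,6R)-3-methyl-7-[(TBDPS-oxy)methyl]-6-(TIPS-oxy)octa-2,7-dienal
Conditions: MnO2, CH2Cl2, rt
Reagents that add atoms: none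
Why: Allylic oxidation with MnO2 gives the E-enal without E/Z isomerisation and without touching the other olefin or the silyl ethers.

Step 7
Reactants: 9 methyl 3-methylbut-2-enoate
Product: 10 (Z)-tert-butyl[(1-methoxy-3-methylbuta-1,3-dien-1-yl)oxy]dimethylsilane
Conditions: LDA, THF/DMPU, −78 °C; then TBSCl
Reagents that add atoms: tert-butyl(chloro)dimethylsilane, CC(C)(C)[Si](C)(C)Cl
Why: γ-Deprotonation of the senecioate and O-silylation of the dienolate give the silyl dienol ether needed for the vinylogous Mukaiyama aldol reaction (the ketene acetal geometry is of no consequence).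

Step 8
Reactants: 8 (2E,6R)-3-methyl-7-[(TBDPS-oxy)methyl]-6-(TIPS-oxy)octa-2,7-dienal; 10 (Z)-tert-butyl[(1-methoxy-3-methylbuta-1,3-dien-1-yl)oxy]dimethylsilane
Product: 11 methyl (2E,5R,6E,10R)-5-(TBS-oxy)-3,7-dimethyl-11-[(TBDPS-oxy)methyl]-10-(TIPS-oxy)dodeca-2,6,11-trienoate
Conditions: chiral 3,3'-diaryl-1,1'-binaphthyl-2,2'-disulfonimide (3 mol %, enantiomer giving 5R), Et2O, −78 °C
Reagents that add atoms: none
Why: Catalytic asymmetric vinylogous Mukaiyama aldol reaction, in which the silylated chiral disulfonimide activates the enal, the dienolate attacks through its γ-carbon on one aldehyde face to set 5R, and silyl transfer delivers the TBS ether directly.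

Step 9
Reactants: 11 methyl (2E,5R,6E,10R)-5-(TBS-oxy)-3,7-dimethyl-11-[(TBDPS-oxy)methyl]-10-(TIPS-oxy)dodeca-2,6,11-trienoate
Product: 12 methyl (3S,5R,6E,10R)-5-(TBS-oxy)-3,7-dimethyl-11-[(TBDPS-oxy)methyl]-10-(TIPS-oxy)dodeca-6,11-dienoate
Conditions: Cu(OAc)2 (3 mol %), DTBM-SEGPHOS (enantiomer giving 3S), (EtO)2MeSiH, t-BuOH, toluene, 0 °C to rt
Reagents that add atoms: none
Why: Ligand-controlled asymmetric conjugate reduction by phosphine-bound CuH reduces only the α,β-unsaturated ester and sets 3S, so the later ketene is a plain alkylketene and no olefin sits in the future three-carbon bridge during the radical step.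

Step 10
Reactants: 12 methyl (3S,5R,6E,10R)-5-(TBS-oxy)-3,7-dimethyl-11-[(TBDPS-oxy)methyl]-10-(TIPS-oxy)dodeca-6,11-dienoate
Product: 13 (3S,5R,6E,10R)-5-(TBS-oxy)-3,7-dimethyl-11-[(TBDPS-oxy)methyl]-10-(TIPS-oxy)dodeca-6,11-dienoic acid
Conditions: LiOH, THF/MeOH/H2O, rt; then 1 M HCl to pH 4
Reagents that add atoms: lithium hydroxide, [Li+].[OH-]
Why: Saponification of the unhindered saturated methyl ester, which the silyl ethers tolerate together with the brief mild acidification.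

Step 11
Reactants: 13 (3S,5R,6E,10R)-5-(TBS-oxy)-3,7-dimethyl-11-[(TBDPS-oxy)methyl]-10-(TIPS-oxy)dodeca-6,11-dienoic acid
Product: 16 (1S,2S,4R,5S,7S)-4-(TBS-oxy)-2,7-dimethyl-7-{(3R)-4-[(TBDPS-oxy)methyl]-3-(TIPS-oxy)pent-4-en-1-yl}bicyclo[3.1.1]heptan-6-one, via acid chloride 14 (not isolated), via alkylketene 15 (not isolated)
Conditions: (COCl)2, DMF (cat.), CH2Cl2, 0 °C to rt; then slow addition to Et3N, toluene, reflux
Reagents that add atoms: none
Why: Intramolecular ketene–olefin [2+2] cycloaddition in which the ketene carbonyl carbon bonds to the less substituted olefin carbon and the α-carbon to the methyl-bearing terminus, giving the bridged bicyclo[3.1.1]heptan-6-one (cyclobutane and six-membered ring at once); addition is suprafacial on the E-olefin so the ring methyl ends syn to the three-carbon bridge, and allylic 1,3-strain (the C–H of the silyloxy carbon eclipses the olefin while the tether attacks from its own face) lets the 5R centre fix the three new ring stereocentres.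

Step 12
Reactants: 16 (1S,2S,4R,5S,7S)-4-(TBS-oxy)-2,7-dimethyl-7-{(3R)-4-[(TBDPS-oxy)methyl]-3-(TIPS-oxy)pent-4-en-1-yl}bicyclo[3.1.1]heptan-6-one
Product: 17 N'-[(1S,2S,4R,5R,7S)-4-(TBS-oxy)-2,7-dimethyl-7-{(3R)-4-[(TBDPS-oxy)methyl]-3-(TIPS-oxy)pent-4-en-1-yl}bicyclo[3.1.1]heptan-6-ylidene]-4-methylbenzenesulfonohydrazide
Conditions: TsNHNH2, MeOH/THF, 40 °C
Reagents that add atoms: 4-methylbenzenesulfonohydrazide, Cc1ccc(cc1)S(=O)(=O)NN
Why: Condensation of the strained cyclobutanone with the sulfonyl hydrazide gives the N-sulfonylhydrazone that serves as radical acceptor; no stereocentre changes and the C=N geometry is immaterial.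

Step 13
Reactants: 17 N'-[(1S,2S,4R,5R,7S)-4-(TBS-oxy)-2,7-dimethyl-7-{(3R)-4-[(TBDPS-oxy)methyl]-3-(TIPS-oxy)pent-4-en-1-yl}bicyclo[3.1.1]heptan-6-ylidene]-4-methylbenzenesulfonohydrazide
Product: 20 (1S,2S,5R,6S,7R,8R,9S,11R)-11-(TBS-oxy)-6-[(TBDPS-oxy)methyl]-2,6,9-trimethyl-5-(TIPS-oxy)tricyclo[5.4.0.0^2,8]undecane, via cyclised sulfonohydrazide 18 (not isolated), via bridgehead diazene 19 (not isolated)
Conditions: Fe(acac)3 (30 mol %), PhSiH3, EtOH/THF, 60 °C; then MeOH, 65 °C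
Reagents that add atoms: none
Why: Proposed new method: hydrogen-atom transfer from the Fe–H species formed from Fe(acac)3 and PhSiH3 to the 1,1-disubstituted olefin (the only olefin in 17) gives a nucleophilic tertiary radical that closes 7-exo onto the carbon of the cyclobutanone sulfonylhydrazone from the cyclobutane face that carries the tether, the sulfonyl-stabilised hydrazinyl radical is reduced to hydrazide 18, and warming expels 4-methylbenzenesulfinate to give monoalkyl diazene 19, which loses N2 and leaves H on the only open (exo) face of that cage carbon (elimination is impossible there); the planar radical adds through a chair-like seven-membered transition state with OTIPS pseudo-equatorial and its larger CH2OTBDPS branch anti to it, so the new methyl (the former =CH2) ends cis and the silyloxymethyl trans to OTIPS; the closest known reaction types are iron-hydride olefin–hydrazone couplings (olefin hydromethylation with formaldehyde sulfonylhydrazone, hydrogen-atom-transfer alkene–hydrazone cyclisations) and the loss of N2 from monoalkyl diazenes in reductive alkylations of sulfonylhydrazones, none shown for a seven-membered ring, a cyclobutylidene hydrazone or traceless C–H formation at a cage carbon.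

Step 14
Reactants: 20 (1S,2S,5R,6S,7R,8R,9S,11R)-11-(TBS-oxy)-6-[(TBDPS-oxy)methyl]-2,6,9-trimethyl-5-(TIPS-oxy)tricyclo[5.4.0.0^2,8]undecane
Product: 21 (1S,2S,5R,6S,7R,8R,9S,11R)-6-[(TBDPS-oxy)methyl]-2,6,9-trimethyl-5-(TIPS-oxy)tricyclo[5.4.0.0^2,8]undecan-11-ol
Conditions: HF·pyridine, pyridine, THF, 0 °C to rt
Reagents that add atoms: none
Why: Fluoride-mediated desilylation under buffered conditions removes the secondary TBS ether much faster than the hindered secondary TIPS and the neopentyl-type primary TBDPS ethers.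

Step 15
Reactants: 21 (1S,2S,5R,6S,7R,8R,9S,11R)-6-[(TBDPS-oxy)methyl]-2,6,9-trimethyl-5-(TIPS-oxy)tricyclo[5.4.0.0^2,8]undecan-11-ol
Product: 23 (1S,2S,5R,6S,7R,8S)-6-[(TBDPS-oxy)methyl]-2,6,9-trimethyl-5-(TIPS-oxy)tricyclo[5.4.0.0^2,8]undec-9-en-11-one, via saturated ketone 22 (not isolated)
Conditions: IBX (4 equiv), DMSO/fluorobenzene, 80 °C
Reagents that add atoms: none
Why: IBX oxidises the alcohol to ketone 22 and then dehydrogenates it (IBX dehydrogenation through the enol) to the enone; enolisation is possible only away from the bridgehead, so a single enone forms and the two temporary stereocentres on the bridge are erased.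

Step 16
Reactants: 23 (1S,2S,5R,6S,7R,8S)-6-[(TBDPS-oxy)methyl]-2,6,9-trimethyl-5-(TIPS-oxy)tricyclo[5.4.0.0^2,8]undec-9-en-11-one
Product: 24 (1S,2S,5R,6S,7R,8S)-5-hydroxy-6-(hydroxymethyl)-2,6,9-trimethyltricyclo[5.4.0.0^2,8]undec-9-en-11-one
Conditions: TBAF, THF, 40 °C; aqueous NH4Cl
Reagents that add atoms: none
Why: Fluoride cleavage of both remaining silyl ethers (Si–F bond formation), which the enone and the non-enolisable bridgehead positions tolerate.

Step 17
Reactants: 24 (1S,2S,5R,6S,7R,8S)-5-hydroxy-6-(hydroxymethyl)-2,6,9-trimethyltricyclo[5.4.0.0^2,8]undec-9-en-11-one; 25 angelic acid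
Product: 27 [(1S,2S,5R,6S,7R,8S)-5-hydroxy-2,6,9-trimethyl-11-oxotricyclo[5.4.0.0^2,8]undec-9-en-6-yl]methyl (2Z)-2-methylbut-2-enoate, via mixed anhydride 26 (not isolated)
Conditions: 25, 2,4,6-trichlorobenzoyl chloride, Et3N, toluene, rt; then 24, toluene, 75 °C (no DMAP)
Reagents that add atoms: none
Why: Yamaguchi-type esterification through the mixed 2,4,6-trichlorobenzoic anhydride without DMAP, conditions known to keep the Z (angelate) geometry, with the primary alcohol reacting before the more hindered secondary one.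

Step 18
Reactants: 27 [(1S,2S,5R,6S,7R,8S)-5-hydroxy-2,6,9-trimethyl-11-oxotricyclo[5.4.0.0^2,8]undec-9-en-6-yl]methyl (2Z)-2-methylbut-2-enoate
Product: 28 [(1S,2S,5R,6S,7R,8S)-5-(acetyloxy)-2,6,9-trimethyl-11-oxotricyclo[5.4.0.0^2,8]undec-9-en-6-yl]methyl (2Z)-2-methylbut-2-enoate
Conditions: Ac2O, DMAP (cat.), pyridine, CH2Cl2, rt
Reagents that add atoms: acetic anhydride, CC(=O)OC(C)=O
Why: DMAP-catalysed acetylation of the remaining secondary alcohol gives the target, and the installed angelate does not isomerise under these mild conditions.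

**Compound list**

1 | 2-bromoprop-2-en-1-ol | OCC(Br)=C | starting material
2 | tert-butyl[(2-bromoprop-2-en-1-yl)oxy]diphenylsilane | C=C(Br)CO[Si](c1ccccc1)(c1ccccc1)C(C)(C)C | intermediate
3 | geranyl acetate, (2E)-3,7-dimethylocta-2,6-dien-1-yl acetate | CC(=O)OC/C=C(\C)CCC=C(C)C | starting material
4 | (2E)-3-methyl-6-oxohex-2-en-1-yl acetate | CC(=O)OC/C=C(\C)CCC=O | intermediate
5 | (2E,6R)-6-hydroxy-3-methyl-7-[(TBDPS-oxy)methyl]octa-2,7-dien-1-yl acetate | CC(=O)OC/C=C(\C)CC[C@@H](O)C(=C)CO[Si](c1ccccc1)(c1ccccc1)C(C)(C)C | intermediate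
6 | (2E,6R)-3-methyl-7-[(TBDPS-oxy)methyl]-6-(TIPS-oxy)octa-2,7-dien-1-yl acetate | CC(=O)OC/C=C(\C)CC[C@@H](O[Si](C(C)C)(C(C)C)C(C)C)C(=C)CO[Si](c1ccccc1)(c1ccccc1)C(C)(C)C | intermediate
7 | (2E,6R)-3-methyl-7-[(TBDPS-oxy)methyl]-6-(TIPS-oxy)octa-2,7-dien-1-ol | OC/C=C(\C)CC[C@@H](O[Si](C(C)C)(C(C)C)C(C)C)C(=C)CO[Si](c1ccccc1)(c1ccccc1)C(C)(C)C | intermediate
8 | (2E,6R)-3-methyl-7-[(TBDPS-oxy)methyl]-6-(TIPS-oxy)octa-2,7-dienal | O=C/C=C(\C)CC[C@@H](O[Si](C(C)C)(C(C)C)C(C)C)C(=C)CO[Si](c1ccccc1)(c1ccccc1)C(C)(C)C | intermediate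
9 | methyl 3-methylbut-2-enoate | COC(=O)C=C(C)C | starting material
10 | (Z)-tert-butyl[(1-methoxy-3-methylbuta-1,3-dien-1-yl)oxy]dimethylsilane | CO\C(O[Si](C)(C)C(C)(C)C)=C\C(C)=C | intermediate
11 | methyl (2E,5R,6E,10R)-5-(TBS-oxy)-3,7-dimethyl-11-[(TBDPS-oxy)methyl]-10-(TIPS-oxy)dodeca-2,6,11-trienoate | COC(=O)/C=C(\C)C[C@@H](O[Si](C)(C)C(C)(C)C)/C=C(\C)CC[C@@H](O[Si](C(C)C)(C(C)C)C(C)C)C(=C)CO[Si](c1ccccc1)(c1ccccc1)C(C)(C)C | intermediate
12 | methyl (3S,5R,6E,10R)-5-(TBS-oxy)-3,7-dimethyl-11-[(TBDPS-oxy)methyl]-10-(TIPS-oxy)dodeca-6,11-dienoate | COC(=O)C[C@@H](C)C[C@@H](O[Si](C)(C)C(C)(C)C)/C=C(\C)CC[C@@H](O[Si](C(C)C)(C(C)C)C(C)C)C(=C)CO[Si](c1ccccc1)(c1ccccc1)C(C)(C)C | intermediate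
13 | (3S,5R,6E,10R)-5-(TBS-oxy)-3,7-dimethyl-11-[(TBDPS-oxy)methyl]-10-(TIPS-oxy)dodeca-6,11-dienoic acid | OC(=O)C[C@@H](C)C[C@@H](O[Si](C)(C)C(C)(C)C)/C=C(\C)CC[C@@H](O[Si](C(C)C)(C(C)C)C(C)C)C(=C)CO[Si](c1ccccc1)(c1ccccc1)C(C)(C)C | intermediate
14 | acid chloride of 13 (same stereocentres) | ClC(=O)C[C@@H](C)C[C@@H](O[Si](C)(C)C(C)(C)C)/C=C(\C)CC[C@@H](O[Si](C(C)C)(C(C)C)C(C)C)C(=C)CO[Si](c1ccccc1)(c1ccccc1)C(C)(C)C | intermediate (not isolated)
15 | monoalkylketene from 14 (C=C=O in place of CH2–COCl; same stereocentres) | O=C=C[C@@H](C)C[C@@H](O[Si](C)(C)C(C)(C)C)/C=C(\C)CC[C@@H](O[Si](C(C)C)(C(C)C)C(C)C)C(=C)CO[Si](c1ccccc1)(c1ccccc1)C(C)(C)C | intermediate (not isolated)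
16 | (1S,2S,4R,5S,7S)-4-(TBS-oxy)-2,7-dimethyl-7-{(3R)-4-[(TBDPS-oxy)methyl]-3-(TIPS-oxy)pent-4-en-1-yl}bicyclo[3.1.1]heptan-6-one (2-methyl and 4-silyloxy syn to the carbonyl bridge; 7-methyl syn to the three-carbon bridge) | O=C1[C@H]2[C@@H](C)C[C@@H](O[Si](C)(C)C(C)(C)C)[C@@H]1[C@@]2(C)CC[C@@H](O[Si](C(C)C)(C(C)C)C(C)C)C(=C)CO[Si](c1ccccc1)(c1ccccc1)C(C)(C)C | intermediate
17 | N'-[(1S,2S,4R,5R,7S)-4-(TBS-oxy)-2,7-dimethyl-7-{(3R)-4-[(TBDPS-oxy)methyl]-3-(TIPS-oxy)pent-4-en-1-yl}bicyclo[3.1.1]heptan-6-ylidene]-4-methylbenzenesulfonohydrazide (C=N geometry unspecified) | Cc1ccc(cc1)S(=O)(=O)NN=C1[C@H]2[C@@H](C)C[C@@H](O[Si](C)(C)C(C)(C)C)[C@@H]1[C@@]2(C)CC[C@@H](O[Si](C(C)C)(C(C)C)C(C)C)C(=C)CO[Si](c1ccccc1)(c1ccccc1)C(C)(C)C | intermediate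
18 | 4-methyl-N'-[tricyclic core of 20 bonded through C7]benzenesulfonohydrazide (ring stereocentres as in 20; nitrogen on the exo face of C7) | CC(C)(C)[Si](c1ccccc1)(c1ccccc1)OC[C@]1(C)[C@]2(NNS(=O)(=O)c4ccc(C)cc4)[C@H]3[C@@H](C)C[C@@H](O[Si](C)(C)C(C)(C)C)[C@@H]2[C@@]3(C)CC[C@H]1O[Si](C(C)C)(C(C)C)C(C)C | intermediate (not isolated)
19 | monoalkyl diazene (HN=N– at C7 of the tricyclic core of 20; stereocentres as in 20) | CC(C)(C)[Si](c1ccccc1)(c1ccccc1)OC[C@]1(C)[C@]2(N=N)[C@H]3[C@@H](C)C[C@@H](O[Si](C)(C)C(C)(C)C)[C@@H]2[C@@]3(C)CC[C@H]1O[Si](C(C)C)(C(C)C)C(C)C | intermediate (not isolated)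
20 | (1S,2S,5R,6S,7R,8R,9S,11R)-11-(TBS-oxy)-6-[(TBDPS-oxy)methyl]-2,6,9-trimethyl-5-(TIPS-oxy)tricyclo[5.4.0.0^2,8]undecane | CC(C)(C)[Si](c1ccccc1)(c1ccccc1)OC[C@]1(C)[C@@H]2[C@H]3[C@@H](C)C[C@@H](O[Si](C)(C)C(C)(C)C)[C@@H]2[C@@]3(C)CC[C@H]1O[Si](C(C)C)(C(C)C)C(C)C | intermediate
21 | (1S,2S,5R,6S,7R,8R,9S,11R)-6-[(TBDPS-oxy)methyl]-2,6,9-trimethyl-5-(TIPS-oxy)tricyclo[5.4.0.0^2,8]undecan-11-ol | CC(C)(C)[Si](c1ccccc1)(c1ccccc1)OC[C@]1(C)[C@@H]2[C@H]3[C@@H](C)C[C@@H](O)[C@@H]2[C@@]3(C)CC[C@H]1O[Si](C(C)C)(C(C)C)C(C)C | intermediate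
22 | (1S,2S,5R,6S,7R,8R,9S)-6-[(TBDPS-oxy)methyl]-2,6,9-trimethyl-5-(TIPS-oxy)tricyclo[5.4.0.0^2,8]undecan-11-one | CC(C)(C)[Si](c1ccccc1)(c1ccccc1)OC[C@]1(C)[C@@H]2[C@H]3[C@@H](C)CC(=O)[C@@H]2[C@@]3(C)CC[C@H]1O[Si](C(C)C)(C(C)C)C(C)C | intermediate (not isolated)
23 | (1S,2S,5R,6S,7R,8S)-6-[(TBDPS-oxy)methyl]-2,6,9-trimethyl-5-(TIPS-oxy)tricyclo[5.4.0.0^2,8]undec-9-en-11-one | CC(C)(C)[Si](c1ccccc1)(c1ccccc1)OC[C@]1(C)[C@@H]2[C@H]3C(C)=CC(=O)[C@@H]2[C@@]3(C)CC[C@H]1O[Si](C(C)C)(C(C)C)C(C)C | intermediate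
24 | (1S,2S,5R,6S,7R,8S)-5-hydroxy-6-(hydroxymethyl)-2,6,9-trimethyltricyclo[5.4.0.0^2,8]undec-9-en-11-one | OC[C@]1(C)[C@@H]2[C@H]3C(C)=CC(=O)[C@@H]2[C@@]3(C)CC[C@H]1O | intermediate
25 | angelic acid, (2Z)-2-methylbut-2-enoic acid | C/C=C(/C)C(O)=O | starting material
26 | (2Z)-2-methylbut-2-enoic 2,4,6-trichlorobenzoic anhydride | C/C=C(/C)C(=O)OC(=O)c1c(Cl)cc(Cl)cc1Cl | intermediate (not isolated)
27 | [(1S,2S,5R,6S,7R,8S)-5-hydroxy-2,6,9-trimethyl-11-oxotricyclo[5.4.0.0^2,8]undec-9-en-6-yl]methyl (2Z)-2-methylbut-2-enoate | C/C=C(/C)C(=O)OC[C@]1(C)[C@@H]2[C@H]3C(C)=CC(=O)[C@@H]2[C@@]3(C)CC[C@H]1O | intermediate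
28 | [(1S,2S,5R,6S,7R,8S)-5-(acetyloxy)-2,6,9-trimethyl-11-oxotricyclo[5.4.0.0^2,8]undec-9-en-6-yl]methyl (2Z)-2-methylbut-2-enoate | C/C=C(/C)C(=O)OC[C@]1(C)[C@@H]2[C@H]3C(C)=CC(=O)[C@@H]2[C@@]3(C)CC[C@H]1OC(C)=O | target

**Totals and risks**

Total step count: 18. Longest linear sequence: 16 steps (3 to 28 through steps 2–6 and 8–18).

Three steps most likely to fail:

Step 13 (the proposed new step). The seven-membered closure may be outrun by simple reduction of the tertiary radical, the diazene may not collapse cleanly, or the selectivity at the quaternary carbon may be low. The fallback uses known chemistry and sets out from cyclobutanone 16. Markovnikov hydrobromination of its only olefin (Co(acac)2, t-BuOOH, Et3SiH, TsBr) gives the tertiary bromide F4 as both epimers, which does not matter. An intramolecular Barbier addition with SmI2/HMPA in THF then closes the seven-membered ring onto the cyclobutanone to give the bridgehead tertiary alcohol F5. Acylation with methyl oxalyl chloride and DMAP gives the methyl oxalate F6, and radical deoxygenation with Bu3SnH/AIBN in refluxing toluene (elimination is blocked at this bridgehead) comes back to the route at 20.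

Step 11. The unactivated alkylketene may dimerise or react sluggishly with an olefin that carries an allylic silyloxy group. The fallback sets out from acid 13. Its chloride 14 is treated with pyrrolidine to give the pyrrolidine amide F1. Tf2O and 2,4,6-collidine in refluxing 1,2-dichloroethane convert F1 into the keteniminium triflate F2, a far stronger electrophile than the ketene, which undergoes the same bridged [2+2] to the cyclobutaniminium triflate F3. Hydrolysis with aqueous NaHCO3 comes back to the route at 16, with the same facial control.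

Step 17. Angelates isomerise easily to tiglates and the neopentyl-type primary alcohol is slow to acylate. The fallback sets out from diol 24 and builds the Z-olefin in place. DCC/DMAP esterification of the primary alcohol with 2-[bis(2,2,2-trifluoroethoxy)phosphoryl]propanoic acid gives the phosphonate ester F7. Still–Gennari olefination with acetaldehyde (KHMDS, 18-crown-6, THF, −78 °C) then gives the Z-2-methylbut-2-enoate and comes back to the route at 27.

**Further compounds**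

F1 | step 11 | pyrrolidine amide of acid 13 (same stereocentres) | O=C(C[C@@H](C)C[C@@H](O[Si](C)(C)C(C)(C)C)/C=C(\C)CC[C@@H](O[Si](C(C)C)(C(C)C)C(C)C)C(=C)CO[Si](c1ccccc1)(c1ccccc1)C(C)(C)C)N1CCCC1
F2 | step 11 | keteniminium triflate from F1 (N-pyrrolidinium ylidene; same stereocentres) | [O-]S(=O)(=O)C(F)(F)F.C1CC[N+](C1)=C=C[C@@H](C)C[C@@H](O[Si](C)(C)C(C)(C)C)/C=C(\C)CC[C@@H](O[Si](C(C)C)(C(C)C)C(C)C)C(=C)CO[Si](c1ccccc1)(c1ccccc1)C(C)(C)C
F3 | step 11 | cyclobutaniminium triflate (pyrrolidinium ylidene in place of the ketone oxygen of 16; same stereocentres) | [O-]S(=O)(=O)C(F)(F)F.C1CC[N+](C1)=C1[C@H]2[C@@H](C)C[C@@H](O[Si](C)(C)C(C)(C)C)[C@@H]1[C@@]2(C)CC[C@@H](O[Si](C(C)C)(C(C)C)C(C)C)C(=C)CO[Si](c1ccccc1)(c1ccccc1)C(C)(C)C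
F4 | step 13 | tertiary bromide from 16 (H and Br added across the side-chain olefin; both epimers at the C–Br carbon) | O=C1[C@H]2[C@@H](C)C[C@@H](O[Si](C)(C)C(C)(C)C)[C@@H]1[C@@]2(C)CC[C@@H](O[Si](C(C)C)(C(C)C)C(C)C)C(C)(Br)CO[Si](c1ccccc1)(c1ccccc1)C(C)(C)C
F5 | step 13 | bridgehead tertiary alcohol (20 with OH on C7 in place of H) | CC(C)(C)[Si](c1ccccc1)(c1ccccc1)OC[C@]1(C)[C@]2(O)[C@H]3[C@@H](C)C[C@@H](O[Si](C)(C)C(C)(C)C)[C@@H]2[C@@]3(C)CC[C@H]1O[Si](C(C)C)(C(C)C)C(C)C
F6 | step 13 | methyl oxalate of F5 | CC(C)(C)[Si](c1ccccc1)(c1ccccc1)OC[C@]1(C)[C@]2(OC(=O)C(=O)OC)[C@H]3[C@@H](C)C[C@@H](O[Si](C)(C)C(C)(C)C)[C@@H]2[C@@]3(C)CC[C@H]1O[Si](C(C)C)(C(C)C)C(C)C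
F7 | step 17 | primary 2-[bis(2,2,2-trifluoroethoxy)phosphoryl]propanoate of diol 24 (both epimers at the phosphonate α-carbon) | CC(C(=O)OC[C@]1(C)[C@@H]2[C@H]3C(C)=CC(=O)[C@@H]2[C@@]3(C)CC[C@H]1O)P(=O)(OCC(F)(F)F)OCC(F)(F)F
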